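A constant read from a falling curve is easily carried too far, past the readings it came from. We want the green flask at 20 min.

| setting | green | violet | flask |
|---|---|---|---|
| substrate | 0.050 M (fed, over 4.0 min) | 0.050 M (fed, over 4.0 min) | 0.050 M (fed, over 4.0 min) |
| enzyme | 5 µM | 2.5 µM | 5.0 µM |
| remark | the very flask that is asked about, followed so far | run made earlier |  |
| time |  |  | 20 min |

| run | time / min | substrate / % | product / % |
|---|---|---|---|
| green | 0.833 | 17 | 0 |
| green | 1.33 | 33 | 4 |
| green | 2.00 | 47 | 0 |
| green | 4.00 | 92 | 11 |
| green | 6.00 | 82 | 17 |
| green | 10.0 | 66 | 34 |
| violet | 1.00 | 25 | 0 |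
| violet | 2.50 | 59 | 2 |
| violet | 5.00 | 91 | 7 |
| violet | 8.00 | 86 | 18 |
| violet | 10.0 | 79 | 19 |
| violet | 15.0 | 71 | 26 |

(standard deviation of a reading: 1.5 percentage points)

1. the species that holds most of what was charged as substrate, at 20 min (product / substrate)
2. the largest share itself, whichever of these holds it, in percent of the substrate charged

The feed ends at 4.0 min, and after it the green flask's substrate falls. At 10.0 min the green flask's substrate and product together hold 100 %, so we read product as the charge minus substrate.

The slope of ln c(substrate) against time is a pseudo-first-order constant. Green gives 0.0554 min⁻¹ after the feed. Violet gives 0.0248 min⁻¹ from 5.00 min to 15.0 min. Green's constant is about twice violet's, and green's enzyme is twice violet's, so we scale violet's slopes by the enzyme ratio.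

First round: from 66 % at 10.0 min, green's constant leaves 37.9 % substrate at 20 min.

Now we put that answer back. It lies below every substrate reading we have after the feed, so we ask whether the constant holds down there. Violet's last stretch, at 79 % to 71 % substrate, lies higher, so it can show a trend and no more. Violet's slope, scaled, is 0.0566 min⁻¹ from 5.00 min to 10.0 min, but 0.0427 min⁻¹ from 10.0 min to 15.0 min, which is less. We call this second value the late constant: the fall of ln c(substrate) per minute at green's enzyme level, on violet's last stretch. With 1.5 percentage points on each reading it is rough.

Second round: the late constant leaves 43.1 % substrate, so we commit to 56.9 % product.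

The forecast says product at 60 %, “the data favour slowing”, which is higher than our figure.

At 20 min the flask gives product at 56.0 %, with substrate at 44.0 %.

    substrate + enzyme → product + enzyme, rate k1*[substrate]*[enzyme]/(1 + ([substrate]/Km1) + ([product]/Kp1)) (0.150 M, 44.0 mM, k = 240 M⁻¹ s⁻¹)

The flask's enzyme still stands at 100 % of its charge at 20.0 min. We run the late constant on from the flask's 44.0 % substrate to a neighbour flask with the same charges, read at 30 min, and it gives 28.7 % substrate. That neighbour flask holds 29.7 % substrate and 70.3 % product.

The runs were computed with made-up constants; scatter was added.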